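The bond broken in the analysis is C4–C4a of the upper pyran ring (ring C). The feature exploited is that upper C4 is a diarylmethine held between C4a of the phloroglucinol-type ring A and C8 of the lower ring D, so a C4 cation stabilised by the trioxygenated ring D can be trapped by the symmetric ring A. In one operation this closes the O1–C2–C3–C4–C4a–C8a ring and sets C4 trans to the C3 oxygen, with the 4→8 bond already in place. The precursor is a flavan-8-yl carbinol bearing an α-silyloxy, β-aryl, β-aryloxy chain, made from 8-lithiated benzylated gallocatechin and an aldehyde whose two stereocentres come from asymmetric epoxidation and phenoxide opening.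

Key step: step 12

Remark: compound 15 is carried as the mixture of both carbinol epimers, because that carbon becomes planar on ionisation in step 12; building blocks 5, 9 and 19 are taken to be purchasable.

Step 1
Reactants: 1 (+)-gallocatechin
Product: 2 penta-O-benzyl-(+)-gallocatechin (benzyl on O5, O7, O3', O4', O5'; free 3-OH)
Conditions: BnBr (5.5 equiv), K2CO3, DMF, 0 °C to rt, argon
Reagents that add atoms: benzyl bromide, BrCc1ccccc1
Why: Williamson etherification in which K2CO3 deprotonates only the five phenols and not the secondary 3-OH, the mild base and low temperature under argon being chosen so that the (2R,3S) centres of the lower unit, which enter the route here, are not epimerised through ring opening.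

Step 2
Reactants: 2 penta-O-benzyl-(+)-gallocatechin
Product: 3 8-bromo-penta-O-benzyl-(+)-gallocatechin (free 3-OH)
Conditions: NBS (1.0 equiv), CH2Cl2, −78 °C to rt
Reagents that add atoms: N-bromosuccinimide, O=C1CCC(=O)N1Br
Why: Electrophilic aromatic bromination, for which C8 (flanked by O1 and the 7-benzyloxy group) is the position that benzylated flavan-3-ols are known to brominate first, so one equivalent of NBS at low temperature should spare C6 and the less activated ring of the pyrogallol unit.

Step 3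
Reactants: 3 8-bromo-penta-O-benzyl-(+)-gallocatechin
Product: 4 8-bromo-hexa-O-benzyl-(+)-gallocatechin (3-O-benzyl)
Conditions: NaH, BnBr, DMF, 0 °C to rt
Reagents that add atoms: benzyl bromide, BrCc1ccccc1
Why: Williamson etherification of the secondary alkoxide, which is safe because all phenols are already capped (no base-induced C2 epimerisation) and the aryl bromide is inert to NaH; it marks the lower 3-oxygen permanently so that only the upper one can later be acylated.

Step 4
Reactants: 5 3,4,5-tris(benzyloxy)benzaldehyde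
Product: 6 methyl (Z)-3-[3,4,5-tris(benzyloxy)phenyl]prop-2-enoate
Conditions: (CF3CH2O)2P(O)CH2CO2Me, KN(SiMe3)2, 18-crown-6, THF, −78 °C
Reagents that add atoms: methyl bis(2,2,2-trifluoroethyl)phosphonoacetate, COC(=O)CP(=O)(OCC(F)(F)F)OCC(F)(F)F
Why: Still–Gennari olefination, in which the electron-poor trifluoroethyl phosphonate under dissociating conditions collapses the kinetically formed adduct before it can equilibrate, so that aromatic aldehydes should give the Z enoate.

Step 5
Reactants: 6 methyl (Z)-3-[3,4,5-tris(benzyloxy)phenyl]prop-2-enoate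
Product: 7 (Z)-3-[3,4,5-tris(benzyloxy)phenyl]prop-2-en-1-ol
Conditions: i-Bu2AlH (2.5 equiv), CH2Cl2, −78 °C; aq. potassium sodium tartrate
Reagents that add atoms: none
Why: 1,2-Reduction of the enoate by i-Bu2AlH at low temperature, which should not touch the alkene or its Z geometry and leaves the benzyl ethers intact.

Step 6
Reactants: 7 (Z)-3-[3,4,5-tris(benzyloxy)phenyl]prop-2-en-1-ol
Product: 8 [(2R,3S)-3-[3,4,5-tris(benzyloxy)phenyl]oxiran-2-yl]methanol (cis-epoxide)
Conditions: Ti(OiPr)4 (0.2 equiv), D-(−)-diethyl tartrate (0.26 equiv), t-BuOOH, 4 Å molecular sieves, CH2Cl2, −20 °C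
Reagents that add atoms: tert-butyl hydroperoxide, CC(C)(C)OO
Why: Katsuki–Sharpless asymmetric epoxidation, in which D-(−)-tartrate directs oxygen to the face that makes the carbinol-bearing epoxide carbon R while syn addition to the Z alkene fixes the aryl-bearing carbon as S, the sieves allowing substoichiometric titanium so that Lewis-acid opening of the benzylic epoxide is limited.

Step 7
Reactants: 8 [(2R,3S)-3-[3,4,5-tris(benzyloxy)phenyl]oxiran-2-yl]methanol; 9 3,5-bis(benzyloxy)phenol
Product: 10 (2R,3R)-3-[3,5-bis(benzyloxy)phenoxy]-3-[3,4,5-tris(benzyloxy)phenyl]propane-1,2-diol (syn)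
Conditions: 9 (1.5 equiv), Cs2CO3 (0.3 equiv), DMF, 70 °C
Reagents that add atoms: none
Why: SN2 opening of the epoxide by the phenoxide at the benzylic carbon with inversion (the activated position, as in known phenoxide openings of 3-arylglycidols), which converts the cis-epoxide into the syn aryloxy/hydroxy pair that becomes the 2,3-cis relationship of ring C; substoichiometric carbonate with excess phenol keeps the alkoxide concentration low to suppress Payne rearrangement, and DMF favours O- over C-alkylation.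

Step 8
Reactants: 10 (2R,3R)-3-[3,5-bis(benzyloxy)phenoxy]-3-[3,4,5-tris(benzyloxy)phenyl]propane-1,2-diol
Product: 11 1,2-bis-O-(tert-butyldimethylsilyl) ether of diol 10
Conditions: TBSOTf (2.5 equiv), 2,6-lutidine, CH2Cl2, 0 °C
Reagents that add atoms: tert-butyldimethylsilyl trifluoromethanesulfonate, CC(C)(C)[Si](C)(C)OS(=O)(=O)C(F)(F)F
Why: Silyl ether formation with the reactive triflate, which should silylate the hindered secondary hydroxyl as well as the primary one under non-nucleophilic base without affecting either stereocentre.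

Step 9
Reactants: 11 1,2-bis-O-(tert-butyldimethylsilyl) ether of diol 10
Product: 12 (2R,3R)-3-[3,5-bis(benzyloxy)phenoxy]-2-(tert-butyldimethylsilyloxy)-3-[3,4,5-tris(benzyloxy)phenyl]propan-1-ol
Conditions: HF·pyridine, pyridine, THF, 0 °C
Reagents that add atoms: none
Why: Selective desilylation, in which buffered HF·pyridine removes the unhindered primary silyl ether much faster than the secondary one flanked by the aryl-bearing carbon, the slightly acidic medium excluding silyl migration.

Step 10
Reactants: 12 (2R,3R)-3-[3,5-bis(benzyloxy)phenoxy]-2-(tert-butyldimethylsilyloxy)-3-[3,4,5-tris(benzyloxy)phenyl]propan-1-ol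
Product: 13 (2S,3R)-3-[3,5-bis(benzyloxy)phenoxy]-2-(tert-butyldimethylsilyloxy)-3-[3,4,5-tris(benzyloxy)phenyl]propanal
Conditions: Dess–Martin periodinane, NaHCO3, CH2Cl2, rt; used directly
Reagents that add atoms: none
Why: Dess–Martin oxidation under buffered, base-free conditions, which should give the aldehyde without epimerising the α-silyloxy centre or eliminating the β-aryloxy group (the descriptor at C2 changes only because of the priority switch).

Step 11
Reactants: 4 8-bromo-hexa-O-benzyl-(+)-gallocatechin; 13 (2S,3R)-3-[3,5-bis(benzyloxy)phenoxy]-2-(tert-butyldimethylsilyloxy)-3-[3,4,5-tris(benzyloxy)phenyl]propanal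
Product: 15 flavan-8-yl carbinol (both epimers at the carbinol carbon), via 8-lithio-hexa-O-benzylgallocatechin 14 (not isolated)
Conditions: 4 (1.3 equiv), n-BuLi, THF, −78 °C; then 13, −78 to −40 °C; H2O
Reagents that add atoms: none
Why: Bromine–lithium exchange followed by 1,2-addition of the aryllithium to the aldehyde, the exchange at C8 being fast at −78 °C and the addition expected to outrun α-deprotonation and β-elimination of aryloxide; the carbinol configuration is irrelevant because it is erased in step 12, and material derived from the minor enantiomer of 13 is from here on a separable diastereomer.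

Step 12
Reactants: 15 flavan-8-yl carbinol (both epimers)
Product: 17 undeca-O-benzyl-3-O-(tert-butyldimethylsilyl)-epigallocatechin-(4β→8)-gallocatechin, via benzylic cation 16 (not isolated)
Conditions: BF3·OEt2 (0.3 equiv), 4 Å molecular sieves, CH2Cl2 (5 mM), −78 to −30 °C
Reagents that add atoms: none
Why: The Lewis acid ionises either carbinol epimer to cation 16, which is delocalised into the 2,4,6-trioxygenated ring D, and an ortho carbon of the 3,5-bis(benzyloxy)phenyl ether, activated by three ortho/para oxygens, attacks it and rearomatises by proton loss. The closest known reaction type is the acid-mediated intramolecular Friedel–Crafts cycloalkylation of 1-aryl-3-aryloxypropan-1-ols to 4-arylchromans, combined with the known 3,4-trans capture of flavan-4-yl cations by phloroglucinol-type arenes. Ring C is the only ring closed: a six-membered closure forming C4–C4a, exo with respect to the quinone-methide-like C4=C8 π-bond of the cation (6-exo-trig) and fused to ring A at C4a–C8a. The only new stereocentre, C4, is set by substrate control from C2 and C3: in the chair-like transition state the C2 aryl group is equatorial and the C3 silyloxy group axial, so the bulky flavanyl group on C4 goes pseudoaxial, anti to the C3–O bond and clear of the peri 5-benzyloxy group, which gives the 4β (3,4-trans, 4R) isomer. The step needs chemoselectivity for ring A over ring B and diastereoselectivity at C4; the first rests on the higher nucleophilicity of the phloroglucinol-type ring and on six-membered closure being preferred over the five-membered indane closure (the two ortho positions are equivalent, so no regiochemical question arises), the second on the preset 2,3-cis pair and the bulky silyl ether. Because the 4→8 bond already exists and the nucleophile is internal, 4→6 isomers and oligomers cannot arise at high dilution.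

Step 13
Reactants: 17 undeca-O-benzyl-3-O-(tert-butyldimethylsilyl)-epigallocatechin-(4β→8)-gallocatechin
Product: 18 undeca-O-benzyl-epigallocatechin-(4β→8)-gallocatechin (free upper 3-OH)
Conditions: Bu4NF, THF, rt to 45 °C
Reagents that add atoms: none
Why: Fluoride-mediated desilylation, which is orthogonal to the benzyl ethers and to the interflavan bond and liberates the only hydroxyl of the molecule.

Step 14
Reactants: 18 undeca-O-benzyl-epigallocatechin-(4β→8)-gallocatechin; 19 3,4,5-tris(benzyloxy)benzoic acid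
Product: 20 tetradeca-O-benzyl epigallocatechin 3-O-gallate-(4β→8)-gallocatechin
Conditions: 19 (2 equiv), DCC, DMAP, CH2Cl2, rt
Reagents that add atoms: none
Why: Steglich esterification, which can only acylate the upper 3-oxygen because the lower one has been a benzyl ether since step 3, and which proceeds with retention at C3.

Step 15
Reactants: 20 tetradeca-O-benzyl epigallocatechin 3-O-gallate-(4β→8)-gallocatechin
Product: 21 epigallocatechin 3-O-gallate-(4β→8)-gallocatechin
Conditions: H2 (1 atm), Pd(OH)2 on carbon, THF/MeOH/H2O, rt; filtration and lyophilisation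
Reagents that add atoms: none
Why: Catalytic hydrogenolysis of all fourteen benzyl ethers under neutral conditions, which should leave the gallate ester, the pyran C2–O1 bonds, the interflavan bond and every stereocentre untouched if the reaction is stopped once debenzylation is complete.

Compound list
1 | (+)-gallocatechin (2R,3S) | Oc1cc(O)c2c(c1)O[C@H](c1cc(O)c(O)c(O)c1)[C@@H](O)C2 | starting material
2 | penta-O-benzyl-(+)-gallocatechin (free 3-OH) | c1c(OCc2ccccc2)cc(OCc2ccccc2)c2c1O[C@H](c1cc(OCc3ccccc3)c(OCc3ccccc3)c(OCc3ccccc3)c1)[C@@H](O)C2 | intermediate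
3 | 8-bromo-penta-O-benzyl-(+)-gallocatechin (free 3-OH) | Brc1c(OCc2ccccc2)cc(OCc2ccccc2)c2c1O[C@H](c1cc(OCc3ccccc3)c(OCc3ccccc3)c(OCc3ccccc3)c1)[C@@H](O)C2 | intermediate
4 | 8-bromo-hexa-O-benzyl-(+)-gallocatechin | Brc1c(OCc2ccccc2)cc(OCc2ccccc2)c2c1O[C@H](c1cc(OCc3ccccc3)c(OCc3ccccc3)c(OCc3ccccc3)c1)[C@@H](OCc1ccccc1)C2 | intermediate
5 | 3,4,5-tris(benzyloxy)benzaldehyde | O=Cc1cc(OCc2ccccc2)c(OCc2ccccc2)c(OCc2ccccc2)c1 | starting material
6 | methyl (Z)-3-[3,4,5-tris(benzyloxy)phenyl]prop-2-enoate | COC(=O)/C=C\c1cc(OCc2ccccc2)c(OCc2ccccc2)c(OCc2ccccc2)c1 | intermediate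
7 | (Z)-3-[3,4,5-tris(benzyloxy)phenyl]prop-2-en-1-ol | OC/C=C\c1cc(OCc2ccccc2)c(OCc2ccccc2)c(OCc2ccccc2)c1 | intermediate
8 | [(2R,3S)-3-[3,4,5-tris(benzyloxy)phenyl]oxiran-2-yl]methanol (cis) | O(Cc1ccccc1)c1cc(cc(OCc2ccccc2)c1OCc1ccccc1)[C@@H]1O[C@@H]1CO | intermediate
9 | 3,5-bis(benzyloxy)phenol | Oc1cc(OCc2ccccc2)cc(OCc2ccccc2)c1 | starting material
10 | (2R,3R)-3-[3,5-bis(benzyloxy)phenoxy]-3-[3,4,5-tris(benzyloxy)phenyl]propane-1,2-diol (syn) | O(Cc1ccccc1)c1cc(cc(OCc2ccccc2)c1OCc1ccccc1)[C@@H](Oc1cc(OCc2ccccc2)cc(OCc2ccccc2)c1)[C@H](O)CO | intermediate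
11 | 1,2-bis-O-(tert-butyldimethylsilyl) ether of diol 10 | O(Cc1ccccc1)c1cc(cc(OCc2ccccc2)c1OCc1ccccc1)[C@@H](Oc1cc(OCc2ccccc2)cc(OCc2ccccc2)c1)[C@H](O[Si](C)(C)C(C)(C)C)CO[Si](C)(C)C(C)(C)C | intermediate
12 | (2R,3R)-3-[3,5-bis(benzyloxy)phenoxy]-2-(tert-butyldimethylsilyloxy)-3-[3,4,5-tris(benzyloxy)phenyl]propan-1-ol | O(Cc1ccccc1)c1cc(cc(OCc2ccccc2)c1OCc1ccccc1)[C@@H](Oc1cc(OCc2ccccc2)cc(OCc2ccccc2)c1)[C@H](O[Si](C)(C)C(C)(C)C)CO | intermediate
13 | (2S,3R)-3-[3,5-bis(benzyloxy)phenoxy]-2-(tert-butyldimethylsilyloxy)-3-[3,4,5-tris(benzyloxy)phenyl]propanal | O(Cc1ccccc1)c1cc(cc(OCc2ccccc2)c1OCc1ccccc1)[C@@H](Oc1cc(OCc2ccccc2)cc(OCc2ccccc2)c1)[C@H](O[Si](C)(C)C(C)(C)C)C=O | intermediate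
14 | 8-lithio-hexa-O-benzyl-(+)-gallocatechin | [Li]c1c(OCc2ccccc2)cc(OCc2ccccc2)c2c1O[C@H](c1cc(OCc3ccccc3)c(OCc3ccccc3)c(OCc3ccccc3)c1)[C@@H](OCc1ccccc1)C2 | intermediate (not isolated)
15 | 1-(hexa-O-benzylgallocatechin-8-yl)-3-[3,5-bis(benzyloxy)phenoxy]-2-(tert-butyldimethylsilyloxy)-3-[3,4,5-tris(benzyloxy)phenyl]propan-1-ol, both epimers at C1 of the chain | O(Cc1ccccc1)c1cc(cc(OCc2ccccc2)c1OCc1ccccc1)[C@@H](Oc1cc(OCc2ccccc2)cc(OCc2ccccc2)c1)[C@H](O[Si](C)(C)C(C)(C)C)C(O)c1c(OCc2ccccc2)cc(OCc2ccccc2)c2c1O[C@H](c1cc(OCc3ccccc3)c(OCc3ccccc3)c(OCc3ccccc3)c1)[C@@H](OCc1ccccc1)C2 | intermediate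
16 | benzylic cation formed from 15 by loss of hydroxide (future upper C4) | O(Cc1ccccc1)c1cc(cc(OCc2ccccc2)c1OCc1ccccc1)[C@@H](Oc1cc(OCc2ccccc2)cc(OCc2ccccc2)c1)[C@H](O[Si](C)(C)C(C)(C)C)[CH+]c1c(OCc2ccccc2)cc(OCc2ccccc2)c2c1O[C@H](c1cc(OCc3ccccc3)c(OCc3ccccc3)c(OCc3ccccc3)c1)[C@@H](OCc1ccccc1)C2 | intermediate (not isolated)
17 | undeca-O-benzyl-3-O-(tert-butyldimethylsilyl)-epigallocatechin-(4β→8)-gallocatechin (upper 2R,3R,4R; lower 2R,3S) | CC(C)(C)[Si](C)(C)O[C@@H]1[C@@H](c2c(OCc3ccccc3)cc(OCc3ccccc3)c3c2O[C@H](c2cc(OCc4ccccc4)c(OCc4ccccc4)c(OCc4ccccc4)c2)[C@@H](OCc2ccccc2)C3)c2c(OCc3ccccc3)cc(OCc3ccccc3)cc2O[C@@H]1c1cc(OCc2ccccc2)c(OCc2ccccc2)c(OCc2ccccc2)c1 | intermediate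
18 | undeca-O-benzyl-epigallocatechin-(4β→8)-gallocatechin (free upper 3-OH) | O[C@@H]1[C@@H](c2c(OCc3ccccc3)cc(OCc3ccccc3)c3c2O[C@H](c2cc(OCc4ccccc4)c(OCc4ccccc4)c(OCc4ccccc4)c2)[C@@H](OCc2ccccc2)C3)c2c(OCc3ccccc3)cc(OCc3ccccc3)cc2O[C@@H]1c1cc(OCc2ccccc2)c(OCc2ccccc2)c(OCc2ccccc2)c1 | intermediate
19 | 3,4,5-tris(benzyloxy)benzoic acid | OC(=O)c1cc(OCc2ccccc2)c(OCc2ccccc2)c(OCc2ccccc2)c1 | starting material
20 | tetradeca-O-benzyl epigallocatechin 3-O-gallate-(4β→8)-gallocatechin | O=C(O[C@@H]1[C@@H](c2c(OCc3ccccc3)cc(OCc3ccccc3)c3c2O[C@H](c2cc(OCc4ccccc4)c(OCc4ccccc4)c(OCc4ccccc4)c2)[C@@H](OCc2ccccc2)C3)c2c(OCc3ccccc3)cc(OCc3ccccc3)cc2O[C@@H]1c1cc(OCc2ccccc2)c(OCc2ccccc2)c(OCc2ccccc2)c1)c1cc(OCc2ccccc2)c(OCc2ccccc2)c(OCc2ccccc2)c1 | intermediate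
21 | epigallocatechin 3-O-gallate-(4β→8)-gallocatechin | O=C(O[C@@H]1[C@@H](c2c(O)cc(O)c3c2O[C@H](c2cc(O)c(O)c(O)c2)[C@@H](O)C3)c2c(O)cc(O)cc2O[C@@H]1c1cc(O)c(O)c(O)c1)c1cc(O)c(O)c(O)c1 | target

Total step count: 15. Longest linear sequence: 12 steps (compound 5 to compound 21, steps 4 to 15); the lower unit joins after 3 steps.

Steps most likely to fail

Step 12. The cation may be diverted by closure onto ring B (five-membered indane formation), by hydride shift or proton loss next to the silyloxy group, or it may be captured with poor facial selectivity at C4. The fallback replaces the intramolecular closure by the established intermolecular Lewis-acid coupling of a C4-activated upper unit with a nucleophilic lower unit. It sets out from compound 2, which is benzylated at O3 (NaH, BnBr, DMF) to hexa-O-benzyl-(+)-gallocatechin F1. Bought (−)-epigallocatechin F2 is benzylated on its five phenols (BnBr, K2CO3, DMF) to penta-O-benzyl-(−)-epigallocatechin F3. This is silylated (TBSOTf, 2,6-lutidine) to 3-O-(tert-butyldimethylsilyl)-penta-O-benzyl-(−)-epigallocatechin F4. F4 is oxidised at C4 with DDQ in the presence of 2-ethoxyethanol to 4β-(2-ethoxyethoxy)-3-O-(tert-butyldimethylsilyl)-penta-O-benzyl-(−)-epigallocatechin F5. TMSOTf-promoted condensation of F5 with an excess of F1 in CH2Cl2 at −78 °C, a reaction class known to be 3,4-trans selective for 2,3-cis electrophiles, should then give compound 17, where the route resumes with step 13. The price is the chromatographic removal of 4→6 isomers and oligomers, which the main route avoids.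

Step 7. Regiocontrol may be lost through Payne rearrangement followed by attack at C1, through attack at C2, or through C-alkylation by the ambident phloroglucinol-type phenoxide. The fallback makes the aryl ether by Mitsunobu inversion instead of epoxide opening and sets out from compound 9. Bought 5-bromo-1,2,3-tris(benzyloxy)benzene F6 is converted with n-BuLi (THF, −78 °C) into 3,4,5-tris(benzyloxy)phenyllithium F7. This is added to bought (R)-2,3-O-isopropylideneglyceraldehyde F8, and the anti (Felkin–Anh) adduct (S)-[3,4,5-tris(benzyloxy)phenyl][(4R)-2,2-dimethyl-1,3-dioxolan-4-yl]methanol F9 is separated from its syn epimer. Mitsunobu reaction of F9 with 9 (PPh3, DIAD, toluene, 0 °C) should invert the benzylic centre and give the aryl ether acetonide F10. Aqueous acetic acid then removes the acetonide and the route is rejoined at compound 10.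

Step 6. Z-Aryl allylic alcohols are slow substrates for the titanium tartrate system, so enantiofacial discrimination may be incomplete and the benzylic epoxide may be opened by the titanium species during the long reaction. The fallback moves the epoxidation one step earlier and changes the catalyst class; it sets out from compound 6. Jacobsen–Katsuki epoxidation of this Z-cinnamate, a privileged substrate type, uses NaOCl, 4-phenylpyridine N-oxide and (S,S)-N,N'-bis(3,5-di-tert-butylsalicylidene)-1,2-cyclohexanediaminomanganese chloride (a salen complex of trivalent manganese, the mirror image of the catalyst that gives (2R,3R)-glycidates from cis-cinnamates) in CH2Cl2 at 0 °C. It should give methyl (2S,3S)-3-[3,4,5-tris(benzyloxy)phenyl]oxirane-2-carboxylate F11. Reduction of the ester with NaBH4 (MeOH/THF, 0 °C) returns to the route at compound 8.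

Further compounds
F1 | step 12 | hexa-O-benzyl-(+)-gallocatechin | c1c(OCc2ccccc2)cc(OCc2ccccc2)c2c1O[C@H](c1cc(OCc3ccccc3)c(OCc3ccccc3)c(OCc3ccccc3)c1)[C@@H](OCc1ccccc1)C2
F2 | step 12 | (−)-epigallocatechin (bought) | Oc1cc(O)c2c(c1)O[C@H](c1cc(O)c(O)c(O)c1)[C@H](O)C2
F3 | step 12 | penta-O-benzyl-(−)-epigallocatechin | c1c(OCc2ccccc2)cc(OCc2ccccc2)c2c1O[C@H](c1cc(OCc3ccccc3)c(OCc3ccccc3)c(OCc3ccccc3)c1)[C@H](O)C2
F4 | step 12 | 3-O-(tert-butyldimethylsilyl)-penta-O-benzyl-(−)-epigallocatechin | c1c(OCc2ccccc2)cc(OCc2ccccc2)c2c1O[C@H](c1cc(OCc3ccccc3)c(OCc3ccccc3)c(OCc3ccccc3)c1)[C@H](O[Si](C)(C)C(C)(C)C)C2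
F5 | step 12 | 4β-(2-ethoxyethoxy)-3-O-(tert-butyldimethylsilyl)-penta-O-benzyl-(−)-epigallocatechin | CC(C)(C)[Si](C)(C)O[C@@H]1[C@@H](OCCOCC)c2c(OCc3ccccc3)cc(OCc3ccccc3)cc2O[C@@H]1c1cc(OCc2ccccc2)c(OCc2ccccc2)c(OCc2ccccc2)c1
F6 | step 7 | 5-bromo-1,2,3-tris(benzyloxy)benzene (bought) | Brc1cc(OCc2ccccc2)c(OCc2ccccc2)c(OCc2ccccc2)c1
F7 | step 7 | 3,4,5-tris(benzyloxy)phenyllithium | [Li]c1cc(OCc2ccccc2)c(OCc2ccccc2)c(OCc2ccccc2)c1
F8 | step 7 | (R)-2,3-O-isopropylideneglyceraldehyde (bought) | CC1(C)OC[C@H](C=O)O1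
F9 | step 7 | (S)-[3,4,5-tris(benzyloxy)phenyl][(4R)-2,2-dimethyl-1,3-dioxolan-4-yl]methanol | O(Cc1ccccc1)c1cc(cc(OCc2ccccc2)c1OCc1ccccc1)[C@H](O)[C@H]1COC(C)(C)O1
F10 | step 7 | (4R)-4-[(R)-[3,5-bis(benzyloxy)phenoxy][3,4,5-tris(benzyloxy)phenyl]methyl]-2,2-dimethyl-1,3-dioxolane | O(Cc1ccccc1)c1cc(cc(OCc2ccccc2)c1OCc1ccccc1)[C@@H](Oc1cc(OCc2ccccc2)cc(OCc2ccccc2)c1)[C@H]1COC(C)(C)O1
F11 | step 6 | methyl (2S,3S)-3-[3,4,5-tris(benzyloxy)phenyl]oxirane-2-carboxylate | O(Cc1ccccc1)c1cc(cc(OCc2ccccc2)c1OCc1ccccc1)[C@@H]1O[C@@H]1C(=O)OC
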